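**Assumption:** the cembrane numbering (C1–C20) is used only for discussion. Both chiral starting materials, (R)-linalool and (S)-carvone, are commercial.

## Retrosynthetic overview
1. The target comes from the protected macrolactone by Eschenmoser α-methylenation and global desilylation. The C3 and C11 carbinols are set late by oxidation/CBS reduction.
2. The 14-membered carbocycle is closed last by an intramolecular SmI2-Barbier reaction (C2 primary iodide + C3 aldehyde). It spans C1/C12 of a preformed seven-membered lactone.
3. The tertiary ε-lactone is made by Baeyer–Villiger ring expansion of a 2,2,5-trisubstituted cyclohexanone from (S)-carvone, so no tertiary-alcohol macrolactonization is needed. The cyclohexanone is built by reductive aldol with the THF-aldehyde, which forms C11–C12.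
4. The THF-diol unit (C4 quaternary, C7, C8) comes from (R)-linalool by SeO2 oxidation, Sharpless epoxidation and 5-exo epoxide opening. The vinyl group becomes the C3 acetal. Ring order: THF, then lactone (BV), then macrocycle.

## Route

**Step 1**
Reactants: 1, (R)-linalool
Product: 2, (E)-8-hydroxylinalool
Conditions: SeO2 (0.1 eq), TBHP, salicylic acid (cat.), CH2Cl2, 0 °C→rt
Reagents that add atoms: SeO2 (O=[Se]=O), TBHP (CC(C)(C)OO)
Why: Riley allylic oxidation hits the (E)-methyl of the trisubstituted alkene, giving the E-allylic alcohol. The C4 stereocentre is untouched.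

**Step 2**
Reactants: 2
Product: 3, (7R,8R)-epoxy alcohol
Conditions: Ti(OiPr)4, D-(−)-DET, TBHP, 4 Å MS, CH2Cl2, −20 °C
Reagents that add atoms: TBHP (CC(C)(C)OO)
Why: Sharpless asymmetric epoxidation of the primary allylic alcohol. The tartrate face selectivity sets the trans-(7R,8R) epoxide, and the tertiary allylic alcohol and vinyl group are inert.

**Step 3**
Reactants: 3
Product: 4, THF-diol
Conditions: CSA (0.1 eq), CH2Cl2, 0 °C
Reagents that add atoms: none
Why: The tertiary C4-OH opens the epoxide 5-exo at C7 with inversion, making C7 (S) and leaving the C8 tertiary OH (R). The β-hydroxyl disfavours the tertiary cation, so THP formation is suppressed, and C4 is retained.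

**Step 4**
Reactants: 4
Product: 5, C3 dimethyl acetal diol
Conditions: O3, CH2Cl2/MeOH, −78 °C; Me2S; then CH(OMe)3, PPTS, rt
Reagents that add atoms: ozone (O=[O+][O-]), trimethyl orthoformate (COC(OC)OC)
Why: Ozonolysis cleaves the only alkene (vinyl→aldehyde, C2 lost), and the aldehyde is masked as its acetal so it survives the later Baeyer–Villiger and homologation steps. No stereocentre is touched.

**Step 5**
Reactants: 5
Product: 6, α-hydroxy aldehyde
Conditions: DMP, NaHCO3, CH2Cl2, rt
Reagents that add atoms: none
Why: Dess–Martin oxidation acts only on the primary alcohol; the tertiary C8-OH cannot be oxidised.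

**Step 6**
Reactants: 6
Product: 7, C8-OTBS aldehyde
Conditions: TBSOTf, 2,6-lutidine, CH2Cl2, −78 °C, 20 min
Reagents that add atoms: TBSOTf (CC(C)(C)[Si](C)(C)OS(=O)(=O)C(F)(F)F)
Why: The silyl triflate is needed for a hindered tertiary alcohol. The low temperature and short time keep the acetal intact, and C8 configuration is retained.

**Step 7**
Reactants: 7
Product: 8, (E)-enal
Conditions: Ph3P=CHCHO, toluene, 90 °C
Reagents that add atoms: (formylmethylene)triphenylphosphorane (O=CC=P(c1ccccc1)(c1ccccc1)c1ccccc1)
Why: Wittig homologation with a stabilised ylide installs C10–C11 and gives the E-enal.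

**Step 8**
Reactants: 8
Product: 9, saturated C11 aldehyde (THF fragment)
Conditions: [(Ph3P)CuH]6 (Stryker), toluene, −40 °C
Reagents that add atoms: none (adds H2)
Why: Copper-hydride conjugate reduction saturates C9=C10 and leaves the aldehyde, TBS ether and acetal intact.

**Step 9**
Reactants: 10, (S)-carvone
Product: 11, (S)-5-acetyl-2-methylcyclohex-2-enone
Conditions: O3 (1 eq), CH2Cl2/MeOH, −78 °C; then PPh3
Reagents that add atoms: ozone (O=[O+][O-])
Why: The electron-rich isopropenyl group is cleaved in preference to the conjugated enone alkene. The C1 stereocentre (carvone C5) is untouched.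

**Step 10**
Reactants: 11
Product: 12, (S)-4-methyl-3-oxocyclohex-4-ene-1-carboxylic acid
Conditions: NaOCl, NaOH, dioxane/H2O, 0 °C
Reagents that add atoms: sodium hypochlorite ([Na+].[O-]Cl)
Why: Haloform reaction of the methyl ketone leaves a single carbon (future C2) on C1.

**Step 11**
Reactants: 12
Product: 13, (S)-5-(hydroxymethyl)-2-methylcyclohex-2-enone
Conditions: BH3·SMe2, THF, 0 °C
Reagents that add atoms: none
Why: Borane reduces the carboxylic acid faster than the conjugated ketone.

**Step 12**
Reactants: 13 + 9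
Product: 14, aldol adduct
Conditions: L-Selectride (2.2 eq), THF, −78 °C, 1 h; then 9, −78→−20 °C
Reagents that add atoms: none (the hydride adds only H)
Why: The first equivalent of L-Selectride deprotonates the CH2OH. The second performs 1,4-reduction, giving the regiospecific tetrasubstituted C12 enolate (Fortunato–Ganem reductive aldol), which adds to the aldehyde. Warming allows retro-aldol equilibration to the diequatorial isomer (C11 chain and C1-CH2OH equatorial, Me axial, so C11 is trans to C2 as required). C11 is obtained as an epimeric mixture that is converged in Steps 15–16.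
Proposed new method: tandem conjugate reduction/aldol with thermodynamic control of the α-quaternary centre. Mechanistically, reversible aldolate formation funnels to the chair isomer with the larger substituent equatorial; the closest known reaction is the L-Selectride reductive aldol.

**Step 13**
Reactants: 14
Product: 15, seven-membered lactone
Conditions: mCPBA, NaHCO3, CH2Cl2, 0 °C→rt
Reagents that add atoms: mCPBA (OOC(=O)c1cccc(Cl)c1)
Why: Baeyer–Villiger oxidation with migration of the tertiary C12 in preference to the primary C15, with retention of configuration, gives the tertiary ε-lactone. The substrate has no alkene (vinyl is masked) so there is no epoxidation.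

**Step 14**
Reactants: 15
Product: 16, primary iodide
Conditions: I2, PPh3, imidazole, CH2Cl2, 0 °C
Reagents that add atoms: I2 (II)
Why: Appel/Garegg–Samuelsson conditions iodinate the primary alcohol selectively, leaving the hindered C11-OH untouched.

**Step 15**
Reactants: 16
Product: 17, C11 ketone
Conditions: DMP, NaHCO3, CH2Cl2
Reagents that add atoms: none
Why: Oxidation destroys the C11 stereochemical mixture, so both epimers converge.

**Step 16**
Reactants: 17
Product: 18, (11R)-alcohol
Conditions: (S)-Me-CBS (0.2 eq), catecholborane, toluene, −78 °C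
Reagents that add atoms: none
Why: CBS reduction is catalyst-controlled. The quaternary C12 is the large group and C10 the small one, so (S)-CBS gives (R)-C11. The lactone and iodide survive at −78 °C.

**Step 17**
Reactants: 18
Product: 19, C3 aldehyde
Conditions: PPTS, acetone/H2O (10:1), 60 °C
Reagents that add atoms: water (O)
Why: Mild acetal hydrolysis; the TBS ether, lactone and iodide are stable. The aldehyde has no α-H, so there is no epimerisation or enolisation.

**Step 18**
Reactants: 19
Product: 20, iodo-aldehyde (C11-OTBS)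
Conditions: TBSOTf, 2,6-lutidine, CH2Cl2, −78 °C
Reagents that add atoms: TBSOTf (CC(C)(C)[Si](C)(C)OS(=O)(=O)C(F)(F)F)
Why: Protecting the C11 alcohol allows a selective C3 oxidation later. The quaternary α-carbon means the aldehyde cannot enolise.

**Step 19**
Reactants: 20
Product: 21, macrocyclic C3 carbinol (C3 epimeric mixture)
Conditions: SmI2 (2.5 eq), NiI2 (cat.), THF, 0 °C, syringe pump at 2 mM
Reagents that add atoms: none
Why: Intramolecular Barbier reaction: the organosamarium from the C2 iodide adds to the C3 aldehyde, closing the 14-membered carbocycle across the lactone. The C3 stereocentre is not controlled here and is fixed in Steps 20–21.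
Proposed new method: macrocyclic SmI2-Barbier bridging the 1,4-positions of a seven-membered lactone. The alkyl iodide is reduced to an organosamarium that is trapped by the non-enolisable aldehyde; the closest known reaction is the Molander-type intramolecular Sm-Barbier.

**Step 20**
Reactants: 21
Product: 22, C3 ketone
Conditions: DMP, NaHCO3, CH2Cl2
Reagents that add atoms: none
Why: Oxidation at C3 is selective because C11 is silylated, and it converges the C3 epimers.

**Step 21**
Reactants: 22
Product: 23, (3S)-alcohol
Conditions: (R)-Me-CBS (0.2 eq), catecholborane, toluene, −78 °C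
Reagents that add atoms: none
Why: The quaternary C4 is the large group and C2 the small one, so (R)-CBS gives (S)-C3 by catalyst control.

**Step 22**
Reactants: 23
Product: 24, Mannich base
Conditions: LDA (4 eq), THF, −78 °C; then Me2N=CH2+ I−
Reagents that add atoms: Eschenmoser's salt (C[N+](C)=C.[I-])
Why: Lactone enolisation at C15, the only α-CH2, followed by aminomethylation. C15 becomes a transient stereocentre (no stereochemistry specified); C12 and C1 are not enolisable.

**Step 23**
Reactants: 24
Product: 25, protected α-methylene lactone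
Conditions: MeI, CH2Cl2; then DBU
Reagents that add atoms: none (MeI ends as Me3N on elimination)
Why: N-Methylation followed by E1cB elimination of Me3N forms the exocyclic methylene.

**Step 24**
Reactants: 25
Product: 26, querciformolide D
Conditions: HF·pyridine, THF/pyridine, 40 °C
Reagents that add atoms: none
Why: Global removal of the tertiary C8 and secondary C11 TBS ethers; the α-methylene lactone is stable to non-basic HF conditions.

## Compound list
1 | (R)-linalool | C=C[C@](C)(O)CCC=C(C)C | starting material
2 | (2E,6R)-2,6-dimethylocta-2,7-diene-1,6-diol | C=C[C@](C)(O)CC/C=C(\C)CO | intermediate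
3 | [(2R,3R)-3-[(3R)-3-hydroxy-3-methylpent-4-en-1-yl]-2-methyloxiran-2-yl]methanol | C=C[C@](C)(O)CC[C@H]1O[C@]1(C)CO | intermediate
4 | (2R)-2-[(2S,5R)-5-ethenyl-5-methyloxolan-2-yl]propane-1,2-diol | C=C[C@@]1(C)CC[C@H](O1)[C@](C)(O)CO | intermediate
5 | (2R)-2-[(2S,5R)-5-(dimethoxymethyl)-5-methyloxolan-2-yl]propane-1,2-diol | COC(OC)[C@@]1(C)CC[C@H](O1)[C@](C)(O)CO | intermediate
6 | (2S)-2-[(2S,5R)-5-(dimethoxymethyl)-5-methyloxolan-2-yl]-2-hydroxypropanal | COC(OC)[C@@]1(C)CC[C@H](O1)[C@](C)(O)C=O | intermediate
7 | (2S)-2-(TBSO)-2-[(2S,5R)-5-(dimethoxymethyl)-5-methyloxolan-2-yl]propanal | COC(OC)[C@@]1(C)CC[C@H](O1)[C@](C)(O[Si](C)(C)C(C)(C)C)C=O | intermediate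
8 | (2E,4R)-4-(TBSO)-4-[(2S,5R)-5-(dimethoxymethyl)-5-methyloxolan-2-yl]pent-2-enal | COC(OC)[C@@]1(C)CC[C@H](O1)[C@](C)(O[Si](C)(C)C(C)(C)C)/C=C/C=O | intermediate
9 | (4R)-4-(TBSO)-4-[(2S,5R)-5-(dimethoxymethyl)-5-methyloxolan-2-yl]pentanal | COC(OC)[C@@]1(C)CC[C@H](O1)[C@](C)(O[Si](C)(C)C(C)(C)C)CCC=O | intermediate
10 | (S)-(+)-carvone | CC1=CC[C@@H](CC1=O)C(C)=C | starting material
11 | (5S)-5-acetyl-2-methylcyclohex-2-en-1-one | CC1=CC[C@@H](CC1=O)C(C)=O | intermediate
12 | (S)-4-methyl-3-oxocyclohex-4-ene-1-carboxylic acid | CC1=CC[C@@H](CC1=O)C(=O)O | intermediate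
13 | (5S)-5-(hydroxymethyl)-2-methylcyclohex-2-en-1-one | CC1=CC[C@@H](CC1=O)CO | intermediate
14 | aldol adduct: cyclohexanone, single C12 epimer, C11 epimeric mixture | OC[C@H]1CC[C@](C)(C(O)CC[C@@](C)(O[Si](C)(C)C(C)(C)C)[C@@H]2CC[C@](C)(C(OC)OC)O2)C(=O)C1 | intermediate
15 | ε-lactone from Baeyer–Villiger | OC[C@H]1CC[C@](C)(C(O)CC[C@@](C)(O[Si](C)(C)C(C)(C)C)[C@@H]2CC[C@](C)(C(OC)OC)O2)OC(=O)C1 | intermediate
16 | primary iodide | IC[C@H]1CC[C@](C)(C(O)CC[C@@](C)(O[Si](C)(C)C(C)(C)C)[C@@H]2CC[C@](C)(C(OC)OC)O2)OC(=O)C1 | intermediate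
17 | C11 ketone | IC[C@H]1CC[C@](C)(C(=O)CC[C@@](C)(O[Si](C)(C)C(C)(C)C)[C@@H]2CC[C@](C)(C(OC)OC)O2)OC(=O)C1 | intermediate
18 | (11R)-alcohol | IC[C@H]1CC[C@](C)([C@H](O)CC[C@@](C)(O[Si](C)(C)C(C)(C)C)[C@@H]2CC[C@](C)(C(OC)OC)O2)OC(=O)C1 | intermediate
19 | C3 aldehyde | IC[C@H]1CC[C@](C)([C@H](O)CC[C@@](C)(O[Si](C)(C)C(C)(C)C)[C@@H]2CC[C@](C)(C=O)O2)OC(=O)C1 | intermediate
20 | iodo-aldehyde, C11-OTBS | IC[C@H]1CC[C@](C)([C@H](O[Si](C)(C)C(C)(C)C)CC[C@@](C)(O[Si](C)(C)C(C)(C)C)[C@@H]2CC[C@](C)(C=O)O2)OC(=O)C1 | intermediate
21 | macrocyclic C3-carbinol (C3 epimeric mixture) | C1C(=O)O[C@]2(C)CC[C@@H]1CC(O)[C@@]1(C)CC[C@H](O1)[C@](C)(O[Si](C)(C)C(C)(C)C)CC[C@H]2O[Si](C)(C)C(C)(C)C | intermediate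
22 | macrocyclic C3 ketone | C1C(=O)O[C@]2(C)CC[C@@H]1CC(=O)[C@@]1(C)CC[C@H](O1)[C@](C)(O[Si](C)(C)C(C)(C)C)CC[C@H]2O[Si](C)(C)C(C)(C)C | intermediate
23 | (3S)-alcohol | C1C(=O)O[C@]2(C)CC[C@@H]1C[C@H](O)[C@@]1(C)CC[C@H](O1)[C@](C)(O[Si](C)(C)C(C)(C)C)CC[C@H]2O[Si](C)(C)C(C)(C)C | intermediate
24 | Mannich base (C15 unspecified) | CN(C)CC1C(=O)O[C@]2(C)CC[C@@H]1C[C@H](O)[C@@]1(C)CC[C@H](O1)[C@](C)(O[Si](C)(C)C(C)(C)C)CC[C@H]2O[Si](C)(C)C(C)(C)C | intermediate
25 | bis-TBS α-methylene lactone | C=C1C(=O)O[C@]2(C)CC[C@@H]1C[C@H](O)[C@@]1(C)CC[C@H](O1)[C@](C)(O[Si](C)(C)C(C)(C)C)CC[C@H]2O[Si](C)(C)C(C)(C)C | intermediate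
26 | querciformolide D | C=C1C(=O)O[C@]2(C)CC[C@@H]1C[C@H](O)[C@@]1(C)CC[C@H](O1)[C@](C)(O)CC[C@H]2O | target

**Total steps:** 24. **Longest linear sequence:** 21 steps, from (R)-linalool (1).

**Three steps most likely to fail**
1. **Step 12 (reductive aldol, C12 relative configuration).** The kinetic axial attack gives the wrong C12 epimer, and the thermodynamic equilibration may be incomplete. Fallback: a "methyl-last" approach. Build the C11–C12 bond on the C12-desmethyl 3-substituted cyclohexanone (from Rh-catalysed asymmetric conjugate vinylation of cyclohexenone, then ozonolysis and reduction). Oxidise to the 1,3-diketone and methylate (MeI, K2CO3), so Me enters axially, cis to C2.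
2. **Step 19 (SmI2 macro-Barbier).** Oligomerisation or pinacol coupling may compete. Fallback: form C2–C3 intermolecularly by Fukuyama coupling (C3 thioester + C2 alkylzinc) on an open-chain bis-vinyl-carbinol precursor, close the ring by RCM at C9=C10, then hydrogenate.
3. **Step 13 (Baeyer–Villiger of the hindered β-hydroxy ketone).** It may be slow, or retro-aldol may occur. Fallback: enzymatic Baeyer–Villiger with a cyclohexanone monooxygenase, which is neutral and tertiary-selective.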